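The readings are simulated from invented constants; noise was put on by code.

First product is wanted here, yet these flasks also consume it, so its share at the end depends on how old it is by then.

| setting | green | red | spring | winter | midnight | noon |
|---|---|---|---|---|---|---|
| starting material | 0.50 M | 0.50 M | 0.50 M | 0.50 M (fed, over 4.80 h) | 0.50 M | 0.50 M |
| coupling partner | 0.65 M | 1.3 M | 0.650 M | 0.650 M | 0.650 M (fed, over 4.80 h) | 0.650 M |
| remark | run made earlier | run made earlier | a closed flask charged with all of it at once and left for 6.0 h | a stirred flask in which starting material is dosed at a steady rate over 4.80 h without added volume, worked up at 6.0 h | a stirred flask in which coupling partner is dosed at a steady rate over 4.80 h without added volume, worked up at 6.0 h | one stirred flow tank at steady state, fed with the mixture as stated, mean residence time 6.0 h |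
| time |  |  | 6.0 h | 6.0 h | 6.0 h |  |

green run (percent of the starting material charged)

| time / h | first product / % | bis adduct / % | tris adduct / % |
|---|---|---|---|
| 0.333 | 18.8 | 3.8 | 0.8 |
| 1.00 | 17.9 | 12.0 | 2.1 |
| 1.50 | 12.2 | 13.2 | 3.6 |
| 2.50 | 5.3 | 14.2 | 5.4 |
| 4.00 | 2.7 | 13.0 | 7.0 |
| 5.00 | 1.1 | 11.5 | 6.5 |
| 6.00 | 0.1 | 11.7 | 7.5 |

red run (percent of the starting material charged)

| time / min | first product / % | bis adduct / % | tris adduct / % |
|---|---|---|---|
| 15.0 | 24.5 | 8.3 | 0.8 |
| 30.0 | 22.9 | 16.3 | 3.5 |
| 50.0 | 15.6 | 22.0 | 6.6 |
| 60.0 | 11.8 | 21.7 | 9.0 |
| 80.0 | 7.4 | 20.6 | 11.2 |
| 90.0 | 6.1 | 19.6 | 11.6 |
| 120 | 2.6 | 17.2 | 12.7 |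

(readings scatter by 0.3 percentage points)

* the set-up with the highest share of first product in all that became first product or bis adduct or tris adduct or tetra adduct or over-reaction product or side product, at the outlet or at the end ("none" if the first two lie within 2 percentage points) (spring / winter / midnight / noon / none)
* share of first product in all that became first product or bis adduct or tris adduct or tetra adduct or over-reaction product or side product, at the outlet or at the end, spring
* share of first product in all that became first product or bis adduct or tris adduct or tetra adduct or over-reaction product or side product, at the outlet or at the end, winter
* share of first product in all that became first product or bis adduct or tris adduct or tetra adduct or over-reaction product or side product, at the outlet or at the end, midnight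
* share of first product in all that became first product or bis adduct or tris adduct or tetra adduct or over-reaction product or side product, at the outlet or at the end, noon

- the stated concentrations are those of everything mixed, before any reaction; amounts are the same in each set-up
- the feed brings no volume worth counting
- the earlier runs were made in a closed, stirred flask

1. Zero of the scale: suppose first product, once formed, is lost with one pseudo-first-order constant k in every set-up. A portion of age a then survives as e^(−ka), and the share asked is this survival averaged over the ages present at the end. The set-ups differ here by their age distributions, which is the engineer's residence-time distribution.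

2. Let t be 6.0 h. In spring the ages lie near t, so the share is about e^(−kt). For winter we assume, as a rough first estimate, that formation follows the feed, which spreads ages evenly from 1.20 h to t; any starting material left when the feed ends adds younger ages, and this window omits them. We book midnight with the same assumed window. In noon the ages are exponential with mean t, which gives 1/(1+kt).

3. A first k comes from the green run, where first product falls from 12.2% to 5.3% in 1.00 h, a slope of 0.834 h⁻¹. This gives spring 0.671%, winter 9.02% and noon 16.7%.

4. The weak link is k: that slope is a net figure, with first product still being formed. The late red run, with twice the partner, falls faster, and we take its slope as the loss constant k of first product, 1.51 h⁻¹. We commit to noon 9.93%, winter and midnight 2.24%, and spring 0.0114%. Noon leads by more than the margin, so our choice is noon.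

The forecast gave spring 0.3%, winter 3.5%, midnight 0.1%, noon 4.2% and best none: "The top two lie within 2 points, so none."

The flask gives spring 1.10%, winter 4.89%, midnight 5.37%, noon 8.16%, and best noon.

    coupling partner + bis adduct → tris adduct + released group (k = 0.0180 M⁻¹ min⁻¹)
    starting material + coupling partner → first product + released group (k = 0.0270 M⁻¹ min⁻¹)
    coupling partner + first product → bis adduct + released group (k = 0.0330 M⁻¹ min⁻¹)
    first product → over-reaction product (k = 0.00950 min⁻¹)
    coupling partner + tris adduct → tetra adduct + released group (k = 0.0210 M⁻¹ min⁻¹)
    first product + released group → side product (k = 0.0500 M⁻¹ min⁻¹)

Put into the tank rule, the 8.16% of noon returns k = 1.88 h⁻¹, above our 1.51 h⁻¹. The assumed winter window with that k gives 1.17% against the 4.89% of winter, so that window and that k do not both hold for winter. With partner as charged in spring, the half-life of first product towards bis adduct is 0.54 h, shorter than the 1.2 h towards over-reaction product. That shorter half-life is short against the 6.0 h of spring, and spring ends at 1.10%.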